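Assumption: ring locants of the target cycloheptenone are used for all intermediates (C1 = ring C=O, C2 = C–CH2OH, C3 = CH=, C4 = quaternary C, C5 = CH with the two-carbon unit, C6 = CH with the 2-oxopropyl group, C7 = CH2); TIPS = tri(propan-2-yl)silyl; the annulation in step 3 is taken to occur anti to the lactone methyl group.

**Retrosynthetic overview**
1. Last bonds: the (Z)-enol ester comes from Ru-catalysed anti-Markovnikov addition of 3-methylbut-2-enoic acid to a C5 ethynyl group; the side-chain alkene comes from a Wittig reaction on an aldehyde that is kept as a dioxolane until the radical chemistry is over.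
2. Key disconnection: the C1–C2 bond of the 2-(hydroxymethyl)cyclohept-2-enone, made by a radical 1,2-acyl shift (one-carbon ring expansion) of a cyclohexanone carrying CBr2CH2OH on C3; that group comes from radical addition of •CBr2CH2OH to a regiodefined silyl enol ether.
3. C4 quaternary centre: cuprate addition to the convex face of a cis-fused cyclohexenone/δ-lactone, enolate kept as the TIPS enol ether; the lactone then gives the C5 alkyne and the C6 2-oxopropyl group.
4. Cyclohexenone: Michael/Michael–elimination annulation of the dienolate of 4-methoxypent-3-en-2-one onto (R)-parasorbic acid (from (R)-pent-4-en-2-ol), which fixes C5/C6 cis.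
5. Ring order: δ-lactone → fused cyclohexenone → lactone opened → six-membered ketone expanded to the seven-membered enone.

**Route**

Step 1
Reactants: 1 (2R)-pent-4-en-2-ol; 2 prop-2-enoyl chloride
Product: 3 (2R)-pent-4-en-2-yl prop-2-enoate
Conditions: Et3N, DMAP (cat.), CH2Cl2, 0 °C
Reagents that add atoms: none
Why: DMAP-catalysed O-acylation of the secondary alcohol; the stereocentre is not touched.

Step 2
Reactants: 3 (2R)-pent-4-en-2-yl prop-2-enoate
Product: 4 (6R)-6-methyl-5,6-dihydro-2H-pyran-2-one [(R)-parasorbic acid]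
Conditions: Grubbs II (3 mol%), CH2Cl2 (0.01 M), 40 °C
Reagents that add atoms: none
Why: Ring-closing metathesis of the acrylate and the terminal alkene closes the unsaturated δ-lactone with loss of ethene.

Step 3
Reactants: 4 (6R)-6-methyl-5,6-dihydro-2H-pyran-2-one; 5 (3E)-4-methoxypent-3-en-2-one
Product: 8 (3R,4aS,8aS)-3,8-dimethyl-3,4,4a,5-tetrahydro-1H-isochromene-1,6(8aH)-dione, via lithium dienolate 6 (not isolated), via methoxy ketone adduct 7 (not isolated)
Conditions: 5, LDA, THF, −78 °C; then 4, −78 → −20 °C; AcOH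
Reagents that add atoms: none
Why: The kinetic cross-conjugated dienolate adds 1,4 to the lactone anti to its methyl group (sets C6), the lactone enolate closes onto the vinylogous ester from the same face (cis fusion, sets C5) and methoxide is expelled: a Michael/Michael–elimination annulation (anionic Diels–Alder equivalent).

Step 4
Reactants: 8 (3R,4aS,8aS)-3,8-dimethyl-3,4,4a,5-tetrahydro-1H-isochromene-1,6(8aH)-dione; 9 2-(2-bromoethyl)-1,3-dioxolane
Product: 12 (3R,4aS,8S,8aS)-8-[2-(1,3-dioxolan-2-yl)ethyl]-3,8-dimethyl-6-(TIPS-oxy)-3,4,4a,5,8,8a-hexahydro-1H-isochromen-1-one, via Grignard reagent 10 (not isolated), via magnesium enolate 11 (not isolated)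
Conditions: 9, Mg, THF; CuBr·SMe2 (0.5 equiv per 10), THF/Me2S, −40 °C; 8, −78 → −30 °C; TIPSOTf, HMPA, −78 → 0 °C
Reagents that add atoms: tri(propan-2-yl)silyl trifluoromethanesulfonate, CC(C)[Si](C(C)C)(C(C)C)OS(=O)(=O)C(F)(F)F
Why: Organocuprate conjugate addition to the β-methyl enone from the convex face of the cis-fused bicycle (anti to the C5 substituent) sets quaternary C4 with the methyl cis to C5's carbonyl, and O-silylation fixes the enolate as C1=C3; the side-chain alkene is held back as a dioxolane because a radical at C2 or C3 would cyclise onto it.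

Step 5
Reactants: 12 (3R,4aS,8S,8aS)-8-[2-(1,3-dioxolan-2-yl)ethyl]-3,8-dimethyl-6-(TIPS-oxy)-3,4,4a,5,8,8a-hexahydro-1H-isochromen-1-one
Product: 14 (2R)-1-[(1S,5R,6R)-5-[2-(1,3-dioxolan-2-yl)ethyl]-6-ethynyl-5-methyl-3-(TIPS-oxy)cyclohex-3-en-1-yl]propan-2-ol, via lactol 13 (not isolated)
Conditions: DIBAL-H, CH2Cl2, −78 °C; MeOH; then K2CO3, Ohira–Bestmann reagent, MeOH, 0 °C → rt
Reagents that add atoms: dimethyl (1-diazo-2-oxopropyl)phosphonate, COP(=O)(OC)C(=[N+]=[N-])C(C)=O
Why: Half-reduction of the lactone to the lactol followed by Seyferth–Gilbert homologation (Ohira–Bestmann) of its open hydroxy-aldehyde form gives the C5 alkyne and frees the side-chain alcohol; C1 stays masked as the silyl enol ether, so no ketone meets the hydride, and C5 is protected from enolisation because the aldehyde sits mainly as the lactol.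

Step 6
Reactants: 14 (2R)-1-[(1S,5R,6R)-5-[2-(1,3-dioxolan-2-yl)ethyl]-6-ethynyl-5-methyl-3-(TIPS-oxy)cyclohex-3-en-1-yl]propan-2-ol
Product: 15 1-[(1R,5R,6R)-5-[2-(1,3-dioxolan-2-yl)ethyl]-6-ethynyl-5-methyl-3-(TIPS-oxy)cyclohex-3-en-1-yl]propan-2-one
Conditions: TPAP (5 mol%), NMO, 4 Å MS, CH2Cl2, rt
Reagents that add atoms: none
Why: Ley–Griffith oxidation of the secondary alcohol gives the 2-oxopropyl group; the carbinol stereocentre, used only to steer step 3, disappears here.

Step 7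
Reactants: 15 1-[(1R,5R,6R)-5-[2-(1,3-dioxolan-2-yl)ethyl]-6-ethynyl-5-methyl-3-(TIPS-oxy)cyclohex-3-en-1-yl]propan-2-one; 16 2,2,2-tribromoethan-1-ol
Product: 17 (3R,4R,5S)-2-(1,1-dibromo-2-hydroxyethyl)-3-[2-(1,3-dioxolan-2-yl)ethyl]-4-ethynyl-3-methyl-5-(2-oxopropyl)cyclohexan-1-one (C2 epimers)
Conditions: 16 (1.3 equiv), Et3B (0.3 equiv), air, CH2Cl2, 0 °C → rt
Reagents that add atoms: none
Why: Kharasch-type atom-transfer radical addition: the electrophilic •CBr2CH2OH radical adds to the electron-rich enol ether carbon C3 (the only reactive π-bond besides the slow terminal alkyne), bromine transfer and loss of TIPS–Br give the ketone; the new C3 centre is irrelevant because it becomes sp2 in step 8.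

Step 8
Reactants: 17 (3R,4R,5S)-2-(1,1-dibromo-2-hydroxyethyl)-3-[2-(1,3-dioxolan-2-yl)ethyl]-4-ethynyl-3-methyl-5-(2-oxopropyl)cyclohexan-1-one
Product: 18 (4R,5R,6S)-4-[2-(1,3-dioxolan-2-yl)ethyl]-5-ethynyl-2-(hydroxymethyl)-4-methyl-6-(2-oxopropyl)cyclohept-2-en-1-one
Conditions: (Bu3Sn)2 (1.1 equiv), hν (sun lamp), PhH (0.01 M), 80 °C
Reagents that add atoms: none
Why: Proposed new method: Bu3Sn• abstracts Br from the CBr2 group, the C2 radical adds 3-exo to C1=O and the cyclopropyloxy radical reopens toward C3 (1,2-acyl shift, forming C1–C2), the ring-expanded C3 radical expels Br• from C2 by fast β-scission to give the conjugated enone directly, and Br• regenerates Bu3Sn• from the distannane, so no hydride donor is present to reduce the radicals early; closest known reactions are the Dowd–Beckwith ring expansion of α-(halomethyl)cycloalkanones and β-bromoalkyl radical fragmentation; no stereocentre is touched.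

Step 9
Reactants: 18 (4R,5R,6S)-4-[2-(1,3-dioxolan-2-yl)ethyl]-5-ethynyl-2-(hydroxymethyl)-4-methyl-6-(2-oxopropyl)cyclohept-2-en-1-one
Product: 19 (4R,5R,6S)-5-ethynyl-2-(hydroxymethyl)-4-methyl-4-(3-oxopropyl)-6-(2-oxopropyl)cyclohept-2-en-1-one
Conditions: 1 M HCl, THF, rt
Reagents that add atoms: water, O
Why: Acid hydrolysis of the dioxolane releases the side-chain aldehyde; the enone, ketone, alkyne and primary alcohol are stable to dilute acid.

Step 10
Reactants: 19 (4R,5R,6S)-5-ethynyl-2-(hydroxymethyl)-4-methyl-4-(3-oxopropyl)-6-(2-oxopropyl)cyclohept-2-en-1-one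
Product: 20 (4R,5R,6S)-5-ethynyl-2-(hydroxymethyl)-4-methyl-4-(4-methylpent-3-en-1-yl)-6-(2-oxopropyl)cyclohept-2-en-1-one
Conditions: iPrPPh3I (2.2 equiv), KHMDS, THF, 0 °C; then 19, −78 → 0 °C
Reagents that add atoms: isopropyl(triphenyl)phosphonium iodide, CC(C)[P+](c1ccccc1)(c1ccccc1)c1ccccc1.[I-]
Why: Wittig olefination with the non-stabilised isopropylidene ylide is far faster on the aldehyde than on either ketone (tetrasubstituted alkene formation from ketones is slow), giving the trisubstituted side-chain alkene; one equivalent of ylide is spent on the free OH.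

Step 11
Reactants: 20 (4R,5R,6S)-5-ethynyl-2-(hydroxymethyl)-4-methyl-4-(4-methylpent-3-en-1-yl)-6-(2-oxopropyl)cyclohept-2-en-1-one; 21 3-methylbut-2-enoic acid
Product: 22 (Z)-2-[(1R,2R,7S)-4-(hydroxymethyl)-2-methyl-2-(4-methylpent-3-en-1-yl)-5-oxo-7-(2-oxopropyl)cyclohept-3-en-1-yl]ethenyl 3-methylbut-2-enoate (CNP0415257.1)
Conditions: [RuCl2(p-cymene)]2 (2 mol%), P(4-ClC6H4)3 (6 mol%), DMAP (8 mol%), toluene, 60 °C
Reagents that add atoms: none
Why: Ru-vinylidene-mediated anti-Markovnikov hydro-oxycarbonylation of the terminal alkyne gives the (Z)-enol ester selectively under neutral conditions that leave the ketones, the allylic alcohol and the alkenes alone.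

**Compound list**
1 | (2R)-pent-4-en-2-ol | C[C@@H](O)CC=C | starting material
2 | prop-2-enoyl chloride | C=CC(Cl)=O | starting material
3 | (2R)-pent-4-en-2-yl prop-2-enoate | C[C@@H](OC(=O)C=C)CC=C | intermediate
4 | (6R)-6-methyl-5,6-dihydro-2H-pyran-2-one | C[C@@H]1CC=CC(=O)O1 | intermediate
5 | (3E)-4-methoxypent-3-en-2-one | CC(=O)/C=C(\C)OC | starting material
6 | lithium (3E)-4-methoxypenta-1,3-dien-2-olate | C=C(O[Li])/C=C(\C)OC | intermediate (not isolated)
7 | (3R,4aS,8aS)-8-methoxy-3,8-dimethyl-3,4,4a,5,8,8a-hexahydro-1H-isochromene-1,6(7H)-dione, C8 epimers, formed as its lithium enolate | C[C@@H]1C[C@H]2CC(=O)CC(C)(OC)[C@H]2C(=O)O1 | intermediate (not isolated)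
8 | (3R,4aS,8aS)-3,8-dimethyl-3,4,4a,5-tetrahydro-1H-isochromene-1,6(8aH)-dione | C[C@@H]1C[C@H]2CC(=O)C=C(C)[C@H]2C(=O)O1 | intermediate
9 | 2-(2-bromoethyl)-1,3-dioxolane | BrCCC1OCCO1 | starting material
10 | [2-(1,3-dioxolan-2-yl)ethyl]magnesium bromide | Br[Mg]CCC1OCCO1 | intermediate (not isolated)
11 | bromomagnesium (3R,4aS,8S,8aS)-8-[2-(1,3-dioxolan-2-yl)ethyl]-3,8-dimethyl-1-oxo-3,4,4a,5,8,8a-hexahydro-1H-isochromen-6-olate | C[C@@H]1C[C@H]2CC(O[Mg]Br)=C[C@](C)(CCC3OCCO3)[C@H]2C(=O)O1 | intermediate (not isolated)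
12 | (3R,4aS,8S,8aS)-8-[2-(1,3-dioxolan-2-yl)ethyl]-3,8-dimethyl-6-{[tri(propan-2-yl)silyl]oxy}-3,4,4a,5,8,8a-hexahydro-1H-isochromen-1-one | C[C@@H]1C[C@H]2CC(O[Si](C(C)C)(C(C)C)C(C)C)=C[C@](C)(CCC3OCCO3)[C@H]2C(=O)O1 | intermediate
13 | (3R,4aS,8S,8aS)-8-[2-(1,3-dioxolan-2-yl)ethyl]-3,8-dimethyl-6-{[tri(propan-2-yl)silyl]oxy}-3,4,4a,5,8,8a-hexahydro-1H-isochromen-1-ol (lactol, both anomers) | C[C@@H]1C[C@H]2CC(O[Si](C(C)C)(C(C)C)C(C)C)=C[C@](C)(CCC3OCCO3)[C@H]2C(O)O1 | intermediate (not isolated)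
14 | (2R)-1-[(1S,5R,6R)-5-[2-(1,3-dioxolan-2-yl)ethyl]-6-ethynyl-5-methyl-3-{[tri(propan-2-yl)silyl]oxy}cyclohex-3-en-1-yl]propan-2-ol | C[C@@H](O)C[C@H]1CC(O[Si](C(C)C)(C(C)C)C(C)C)=C[C@](C)(CCC2OCCO2)[C@H]1C#C | intermediate
15 | 1-[(1R,5R,6R)-5-[2-(1,3-dioxolan-2-yl)ethyl]-6-ethynyl-5-methyl-3-{[tri(propan-2-yl)silyl]oxy}cyclohex-3-en-1-yl]propan-2-one | CC(=O)C[C@H]1CC(O[Si](C(C)C)(C(C)C)C(C)C)=C[C@](C)(CCC2OCCO2)[C@H]1C#C | intermediate
16 | 2,2,2-tribromoethan-1-ol | OCC(Br)(Br)Br | starting material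
17 | (3R,4R,5S)-2-(1,1-dibromo-2-hydroxyethyl)-3-[2-(1,3-dioxolan-2-yl)ethyl]-4-ethynyl-3-methyl-5-(2-oxopropyl)cyclohexan-1-one (C2 epimers) | CC(=O)C[C@H]1CC(=O)C(C(Br)(Br)CO)[C@](C)(CCC2OCCO2)[C@H]1C#C | intermediate
18 | (4R,5R,6S)-4-[2-(1,3-dioxolan-2-yl)ethyl]-5-ethynyl-2-(hydroxymethyl)-4-methyl-6-(2-oxopropyl)cyclohept-2-en-1-one | CC(=O)C[C@H]1CC(=O)C(CO)=C[C@](C)(CCC2OCCO2)[C@H]1C#C | intermediate
19 | (4R,5R,6S)-5-ethynyl-2-(hydroxymethyl)-4-methyl-4-(3-oxopropyl)-6-(2-oxopropyl)cyclohept-2-en-1-one | CC(=O)C[C@H]1CC(=O)C(CO)=C[C@](C)(CCC=O)[C@H]1C#C | intermediate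
20 | (4R,5R,6S)-5-ethynyl-2-(hydroxymethyl)-4-methyl-4-(4-methylpent-3-en-1-yl)-6-(2-oxopropyl)cyclohept-2-en-1-one | CC(=O)C[C@H]1CC(=O)C(CO)=C[C@](C)(CCC=C(C)C)[C@H]1C#C | intermediate
21 | 3-methylbut-2-enoic acid | CC(C)=CC(=O)O | starting material
22 | (Z)-2-[(1R,2R,7S)-4-(hydroxymethyl)-2-methyl-2-(4-methylpent-3-en-1-yl)-5-oxo-7-(2-oxopropyl)cyclohept-3-en-1-yl]ethenyl 3-methylbut-2-enoate | CC(=O)C[C@H]1CC(=O)C(CO)=C[C@](C)(CCC=C(C)C)[C@H]1/C=C\OC(=O)C=C(C)C | target

**Totals and risks**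
Total step count: 11. Longest linear sequence: 11 (1 → 22); 5, 9, 16 and 21 enter as bought materials.

Most likely to fail – step 8 (radical ring expansion). The 1,2-acyl shift of an α-bromo radical is untested and may be slow; competing paths are 1,6-hydrogen transfer from the acetal C–H, 5-exo attack on the ethynyl group and loss of HBr from 17. Fallback: set out from 17 and go to a two-electron pathway. SmI2 (2.2 equiv, THF/HMPA, −78 °C) reduces one C–Br bond to an α-bromo organosamarium that adds to the C1 ketone and gives the bromocyclopropanol 7-bromo-7-(hydroxymethyl)bicyclo[4.1.0]heptan-1-ol derivative F5. On warming, or with AgOTf, this opens with loss of bromide and cleavage of the old C1–C3 bond and returns to the route at 18.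

Second – step 7 (radical alkylation of the silyl enol ether). C3 is flanked by the quaternary carbon, so addition may be slow and the reagent may be consumed by telomerisation or attack on the alkyne. Fallback: set out from 15 and replace the radical alkylation and expansion by carbene chemistry. Dibromocarbene from PhHgCBr3 (benzene, 80 °C, neutral) cyclopropanates the enol ether to the 7,7-dibromo-1-(TIPS-oxy)bicyclo[4.1.0]heptane derivative F3. Heating in toluene opens it, with loss of TIPS–Br, to (4R,5R,6S)-2-bromo-4-[2-(1,3-dioxolan-2-yl)ethyl]-5-ethynyl-4-methyl-6-(2-oxopropyl)cyclohept-2-en-1-one F4. Stille coupling with (tributylstannyl)methanol (Pd(PPh3)4, dioxane, 90 °C) then gives 18, where the route is rejoined; 17 and step 8 are bypassed.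

Third – step 3 (annulation). The second Michael addition creates a fully substituted carbon next to the ring fusion; the lactone could also suffer 1,2-attack, or the fusion could equilibrate under the basic conditions. Fallback: set out from 4 and build the ring by a concerted cycloaddition. (E)-Pent-3-en-2-one is silylated (TMSOTf, Et3N) to (3E)-2-(trimethylsilyloxy)penta-1,3-diene F1. Thermal Diels–Alder reaction with 4 (toluene, 150 °C, sealed tube), anti to the lactone methyl and endo, gives the cis-fused (3R,4aS,8aS)-3,8-dimethyl-6-(trimethylsilyloxy)-3,4,4a,5,8,8a-hexahydro-1H-isochromen-1-one F2. Saegusa–Larock oxidation (Pd(OAc)2 cat., O2, DMSO) converts the silyl enol ether into the enone and returns to the route at 8.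

**Further compounds**
F1 | step 3 | (3E)-2-(trimethylsilyloxy)penta-1,3-diene | C=C(O[Si](C)(C)C)/C=C/C
F2 | step 3 | (3R,4aS,8aS)-3,8-dimethyl-6-(trimethylsilyloxy)-3,4,4a,5,8,8a-hexahydro-1H-isochromen-1-one (C8 from endo addition) | C[C@@H]1C[C@H]2CC(O[Si](C)(C)C)=CC(C)[C@H]2C(=O)O1
F3 | step 7 | 1-[(3R,4R)-7,7-dibromo-5-[2-(1,3-dioxolan-2-yl)ethyl]-4-ethynyl-5-methyl-1-{[tri(propan-2-yl)silyl]oxy}bicyclo[4.1.0]heptan-3-yl]propan-2-one (dibromocarbene adduct of 15) | CC(=O)C[C@H]1CC2(O[Si](C(C)C)(C(C)C)C(C)C)C(C2(Br)Br)[C@](C)(CCC3OCCO3)[C@H]1C#C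
F4 | step 7 | (4R,5R,6S)-2-bromo-4-[2-(1,3-dioxolan-2-yl)ethyl]-5-ethynyl-4-methyl-6-(2-oxopropyl)cyclohept-2-en-1-one | CC(=O)C[C@H]1CC(=O)C(Br)=C[C@](C)(CCC2OCCO2)[C@H]1C#C
F5 | step 8 | 1-[(3S,4R)-7-bromo-5-[2-(1,3-dioxolan-2-yl)ethyl]-4-ethynyl-1-hydroxy-7-(hydroxymethyl)-5-methylbicyclo[4.1.0]heptan-3-yl]propan-2-one (bromocyclopropanol from 17) | CC(=O)C[C@H]1CC2(O)C(C2(Br)CO)[C@](C)(CCC3OCCO3)[C@H]1C#C
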